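The route rests on disconnecting the C5–C1′ bond between the vinylic carbon C5 of the 3,6-dihydro-2H-pyran ring and the first CH2 of the C16 polyene chain. The key step exploits the endocyclic C4=C5 alkene flanked by the allylic ether carbon C6: C5 is carried as a ring alkenyl iodide, made by 6-endo iodoetherification of a β-hydroxyallene, and the chain's CH2–CH2–CH=C end as the terminal vinyl group of a farnesal-derived tetraene. In one flask, 9-BBN hydroboration of the tetraene, B-alkyl Suzuki–Miyaura coupling and saponification of the activated acrylate ester give the target acid directly; the (S) centre at C2 comes from an asymmetric Morita–Baylis–Hillman reaction.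

Key step: step 7

Remark: ring atoms are numbered O1, C2 (stereocentre), C3, C4, C5, C6 and chain atoms C1′ onward; α-isocupreine, the catalyst of step 3, is assumed to be prepared from quinine in one acid-mediated operation.

Step 1
Reactants: 1 but-3-yn-1-ol
Product: 3 penta-3,4-dien-1-ol, via 5-[di(propan-2-yl)amino]pent-3-yn-1-ol 2 (not isolated)
Conditions: (CH2O)n (2 equiv), CuI (0.5 equiv), i-Pr2NH (2 equiv), 1,4-dioxane, reflux
Reagents that add atoms: paraformaldehyde (formaldehyde equivalent), C=O
Why: Crabbé homologation, in which the monovalent-copper acetylide of 1 condenses with formaldehyde and diisopropylamine to the propargylic amine 2, and copper-mediated 1,5-hydride transfer from an N-isopropyl C–H with loss of the imine then gives the terminal allene; the free primary hydroxyl is tolerated.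

Step 2
Reactants: 3 penta-3,4-dien-1-ol
Product: 4 penta-3,4-dienal
Conditions: Dess–Martin periodinane (1.2 equiv), CH2Cl2, 0 °C → rt; crude solution used at once
Reagents that add atoms: none
Why: Dess–Martin oxidation is fast and base-free, so the β,γ-allenic aldehyde should form without the enolisation that would move the allene into conjugation.

Step 3
Reactants: 4 penta-3,4-dienal; 5 1,1,1,3,3,3-hexafluoropropan-2-yl acrylate
Product: 6 1,1,1,3,3,3-hexafluoropropan-2-yl (3S)-3-hydroxy-2-methylidenehepta-5,6-dienoate
Conditions: 5 (1.3 equiv), α-isocupreine (10 mol %), DMF, −55 °C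
Reagents that add atoms: none
Why: Asymmetric Morita–Baylis–Hillman reaction, in which the quinuclidine nitrogen of the cage-shaped cinchona catalyst adds to the strongly activated acrylate, the resulting enolate adds to the aldehyde while the quinoline 6′-OH hydrogen-bonds the aldolate, and the quinine-derived α-isocupreine should deliver the S carbinol (its quinidine-derived pseudoenantiomer β-isocupreidine gives R); the low temperature and the fast reaction of an unbranched aldehyde should keep enolisation of 4 in the background.

Step 4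
Reactants: 6 1,1,1,3,3,3-hexafluoropropan-2-yl (3S)-3-hydroxy-2-methylidenehepta-5,6-dienoate
Product: 7 1,1,1,3,3,3-hexafluoropropan-2-yl 2-[(2S)-5-iodo-3,6-dihydro-2H-pyran-2-yl]prop-2-enoate
Conditions: NIS (1.2 equiv), CH2Cl2, 0 °C → rt, dark
Reagents that add atoms: N-iodosuccinimide, O=C1CCC(=O)N1I
Why: Electrophilic 6-endo iodoetherification of a β-hydroxyallene, in which the carbinol oxygen opens the iodonium at the terminal CH2 (C6) so that iodine ends on the central carbon (C5) and the C4=C5 alkene is endocyclic, the 4-exo closure to an oxetane being strained; the electron-poor acrylate alkene is inert to NIS and the C2 stereocentre is not touched.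

Step 5
Reactants: 8 (2E,6E)-farnesol
Product: 9 (2E,6E)-farnesal
Conditions: activated MnO2 (15 equiv), hexane, rt
Reagents that add atoms: none
Why: Allylic oxidation with MnO2 stops at the enal and should leave the trisubstituted alkenes and their E geometry untouched.

Step 6
Reactants: 9 (2E,6E)-farnesal
Product: 10 (3E,7E)-4,8,12-trimethyltrideca-1,3,7,11-tetraene
Conditions: Ph3PCH3Br, KOt-Bu, THF, 0 °C → rt
Reagents that add atoms: methyltriphenylphosphonium bromide, C[P+](c1ccccc1)(c1ccccc1)c1ccccc1.[Br-]
Why: Wittig methylenation with the non-stabilised ylide is 1,2-selective on the enal and creates only a terminal CH2=, so the former 2E (now 3E) alkene keeps its geometry.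

Step 7
Reactants: 10 (3E,7E)-4,8,12-trimethyltrideca-1,3,7,11-tetraene; 7 1,1,1,3,3,3-hexafluoropropan-2-yl 2-[(2S)-5-iodo-3,6-dihydro-2H-pyran-2-yl]prop-2-enoate
Product: 13 2-[(2S)-5-[(3E,7E)-4,8,12-trimethyltrideca-3,7,11-trien-1-yl]-3,6-dihydro-2H-pyran-2-yl]prop-2-enoic acid (target), via B-alkyl-9-BBN adduct 11 (not isolated), via sodium iodo-dihydropyranylacrylate 12 (not isolated)
Conditions: a) 10 (1.5 equiv), 9-BBN dimer, THF, 0 °C → rt; b) 7, 3 M aq NaOH (4 equiv), THF, 0 °C, 20 min; c) both solutions combined, Pd(dppf)Cl2·CH2Cl2 (5 mol %), AsPh3 (10 mol %), DMF, rt → 40 °C; d) 1 M HCl to pH 3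
Reagents that add atoms: sodium hydroxide, [Na+].[OH-]
Why: 9-BBN adds across the only monosubstituted alkene of 10, the terminal vinyl group of the 1,3-diene, with boron on C1 (the three trisubstituted alkenes are too hindered), giving the primary alkylborane 11, while hydroxide cleaves the activated hexafluoroisopropyl ester of 7 to the carboxylate 12, whose acrylate is then no longer an electrophile. Zerovalent palladium inserts into the C5–I bond of 12, the hydroxyborate of 11 hands its primary alkyl group to palladium and reductive elimination forms the C5–C1′ bond; acidification releases 13. The closest known reaction type is the B-alkyl Suzuki–Miyaura coupling of cycloalkenyl iodides with 9-BBN adducts of terminal alkenes. No ring is closed and no stereocentre is formed: the dihydropyran ring and its S centre at C2, which is remote from C5 and not epimerisable as the carboxylate, are carried through unchanged, the ring fixes the C4=C5 geometry and the E alkenes of the chain are spectators. The step needs regio- and chemoselective hydroboration, transfer of the primary alkyl group in preference to the bicyclic B–C bonds, and coupling faster than β-hydride elimination or β-alkoxide loss from the alkenylpalladium; the bulk of 9-BBN, its bicyclic framework and the wide-bite-angle dppf ligand with AsPh3 should secure these.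

Compound list
1 | but-3-yn-1-ol | C#CCCO | starting material
2 | 5-[di(propan-2-yl)amino]pent-3-yn-1-ol | CC(C)N(CC#CCCO)C(C)C | intermediate
3 | penta-3,4-dien-1-ol | C=C=CCCO | intermediate
4 | penta-3,4-dienal | C=C=CCC=O | intermediate
5 | 1,1,1,3,3,3-hexafluoropropan-2-yl acrylate | C=CC(=O)OC(C(F)(F)F)C(F)(F)F | starting material
6 | 1,1,1,3,3,3-hexafluoropropan-2-yl (3S)-3-hydroxy-2-methylidenehepta-5,6-dienoate | C=C(C(=O)OC(C(F)(F)F)C(F)(F)F)[C@@H](O)CC=C=C | intermediate
7 | 1,1,1,3,3,3-hexafluoropropan-2-yl 2-[(2S)-5-iodo-3,6-dihydro-2H-pyran-2-yl]prop-2-enoate | C=C(C(=O)OC(C(F)(F)F)C(F)(F)F)[C@@H]1CC=C(I)CO1 | intermediate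
8 | (2E,6E)-farnesol, (2E,6E)-3,7,11-trimethyldodeca-2,6,10-trien-1-ol | OC/C=C(\C)CC/C=C(\C)CCC=C(C)C | starting material
9 | (2E,6E)-farnesal, (2E,6E)-3,7,11-trimethyldodeca-2,6,10-trienal | O=C/C=C(\C)CC/C=C(\C)CCC=C(C)C | intermediate
10 | (3E,7E)-4,8,12-trimethyltrideca-1,3,7,11-tetraene | C=C/C=C(\C)CC/C=C(\C)CCC=C(C)C | intermediate
11 | 9-[(3E,7E)-4,8,12-trimethyltrideca-3,7,11-trien-1-yl]-9-borabicyclo[3.3.1]nonane | B1(CC/C=C(\C)CC/C=C(\C)CCC=C(C)C)C2CCCC1CCC2 | intermediate
12 | sodium 2-[(2S)-5-iodo-3,6-dihydro-2H-pyran-2-yl]prop-2-enoate | C=C(C(=O)[O-])[C@@H]1CC=C(I)CO1.[Na+] | intermediate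
13 | 2-[(2S)-5-[(3E,7E)-4,8,12-trimethyltrideca-3,7,11-trien-1-yl]-3,6-dihydro-2H-pyran-2-yl]prop-2-enoic acid | C=C(C(=O)O)[C@@H]1CC=C(CC/C=C(\C)CC/C=C(\C)CCC=C(C)C)CO1 | target

Total step count: 7. Longest linear sequence: 5 (steps 1, 2, 3, 4 and 7); the chain branch (steps 5 and 6) joins in step 7.

Steps most likely to fail

Step 3. What may go wrong is amine-induced enolisation of the β,γ-allenic aldehyde, which lets the allene drift into conjugation before the C–C bond forms, or insufficient facial discrimination with this small unbranched aldehyde. The fallback builds the carbinol under non-basic conditions and resolves it. It sets out from 4: the α-aluminated acrylate made from methyl propiolate with i-Bu2AlH and N-methylmorpholine N-oxide (THF, 0 °C) should add to 4 to give racemic methyl 3-hydroxy-2-methylidenehepta-5,6-dienoate F1. Lipase-catalysed acylation (Burkholderia cepacia lipase, vinyl acetate, t-BuOMe) is expected, by the empirical size rule for secondary alcohols with the acrylate arm as the larger group, to convert the R alcohol into methyl (3R)-3-acetoxy-2-methylidenehepta-5,6-dienoate F2 and to leave methyl (3S)-3-hydroxy-2-methylidenehepta-5,6-dienoate F3. F3 would be cyclised with NIS as in step 4 to methyl 2-[(2S)-5-iodo-3,6-dihydro-2H-pyran-2-yl]prop-2-enoate F4, and F4 coupled with 11 (Pd(dppf)Cl2, AsPh3, Cs2CO3, DMF/THF/H2O) to methyl 2-[(2S)-5-[(3E,7E)-4,8,12-trimethyltrideca-3,7,11-trien-1-yl]-3,6-dihydro-2H-pyran-2-yl]prop-2-enoate F5. LiOH added to the same flask would saponify F5, so the fallback comes back to the route at 13.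

Step 7. What may go wrong is protodeboronation or β-hydride elimination of the alkyl group outrunning transmetalation, incomplete or unselective hydroboration of the diene terminus, or hydroxide-induced degradation of the acrylate before the ester is cleaved. The fallback is a Negishi coupling under neutral, anhydrous conditions with a separate saponification. It sets out from 10 and 7: hydroboration of 10 to 11 followed by NaOH/H2O2 should give (3E,7E)-4,8,12-trimethyltrideca-3,7,11-trien-1-ol F6, and I2/PPh3/imidazole would convert it into (3E,7E)-1-iodo-4,8,12-trimethyltrideca-3,7,11-triene F7. Zinc insertion (Zn dust, LiCl, THF) would give [(3E,7E)-4,8,12-trimethyltrideca-3,7,11-trien-1-yl]zinc iodide F8, which would be coupled with 7 (Pd(OAc)2, SPhos, THF/NMP, rt) to 1,1,1,3,3,3-hexafluoropropan-2-yl 2-[(2S)-5-[(3E,7E)-4,8,12-trimethyltrideca-3,7,11-trien-1-yl]-3,6-dihydro-2H-pyran-2-yl]prop-2-enoate F9. LiOH in aqueous THF at 0 °C would then cleave the activated ester, and the fallback comes back to the route at 13.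

Step 4. What may go wrong is slow or unselective ring closure, because the carbinol oxygen is deactivated by the neighbouring acrylate and the iodonium can also be opened at the central allene carbon to a five-membered enol ether. The fallback separates ring closure from halogenation by π-acid catalysis. It sets out from 6: Ph3PAuCl/AgBF4 (5 mol % each, CH2Cl2, rt) should trigger 6-endo oxyauration to the C5-aurated dihydropyran [(6S)-6-{3-[(1,1,1,3,3,3-hexafluoropropan-2-yl)oxy]-3-oxoprop-1-en-2-yl}-5,6-dihydro-2H-pyran-3-yl](triphenylphosphane)gold F10. NIS present in the same flask would convert F10 by iododeauration into 7, where the fallback comes back to the route.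

Further compounds
F1 | step 3 | methyl 3-hydroxy-2-methylidenehepta-5,6-dienoate (racemic) | C=C(C(=O)OC)C(O)CC=C=C
F2 | step 3 | methyl (3R)-3-acetoxy-2-methylidenehepta-5,6-dienoate | C=C(C(=O)OC)[C@H](OC(C)=O)CC=C=C
F3 | step 3 | methyl (3S)-3-hydroxy-2-methylidenehepta-5,6-dienoate | C=C(C(=O)OC)[C@@H](O)CC=C=C
F4 | step 3 | methyl 2-[(2S)-5-iodo-3,6-dihydro-2H-pyran-2-yl]prop-2-enoate | C=C(C(=O)OC)[C@@H]1CC=C(I)CO1
F5 | step 3 | methyl 2-[(2S)-5-[(3E,7E)-4,8,12-trimethyltrideca-3,7,11-trien-1-yl]-3,6-dihydro-2H-pyran-2-yl]prop-2-enoate | C=C(C(=O)OC)[C@@H]1CC=C(CC/C=C(\C)CC/C=C(\C)CCC=C(C)C)CO1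
F6 | step 7 | (3E,7E)-4,8,12-trimethyltrideca-3,7,11-trien-1-ol | OCC/C=C(\C)CC/C=C(\C)CCC=C(C)C
F7 | step 7 | (3E,7E)-1-iodo-4,8,12-trimethyltrideca-3,7,11-triene | ICC/C=C(\C)CC/C=C(\C)CCC=C(C)C
F8 | step 7 | [(3E,7E)-4,8,12-trimethyltrideca-3,7,11-trien-1-yl]zinc iodide | I[Zn]CC/C=C(\C)CC/C=C(\C)CCC=C(C)C
F9 | step 7 | 1,1,1,3,3,3-hexafluoropropan-2-yl 2-[(2S)-5-[(3E,7E)-4,8,12-trimethyltrideca-3,7,11-trien-1-yl]-3,6-dihydro-2H-pyran-2-yl]prop-2-enoate | C=C(C(=O)OC(C(F)(F)F)C(F)(F)F)[C@@H]1CC=C(CC/C=C(\C)CC/C=C(\C)CCC=C(C)C)CO1
F10 | step 4 | [(6S)-6-{3-[(1,1,1,3,3,3-hexafluoropropan-2-yl)oxy]-3-oxoprop-1-en-2-yl}-5,6-dihydro-2H-pyran-3-yl](triphenylphosphane)gold | C=C(C(=O)OC(C(F)(F)F)C(F)(F)F)[C@@H]1CC=C([Au-][P+](c2ccccc2)(c2ccccc2)c2ccccc2)CO1
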